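The plan cuts the C4–CH3 bond (eudesmane numbering) last and the ring A bonds C4–C5 and C1–C10 before it. Two features are used: the O-aryl on C4 is ortho to the free phenol, so C4, both oxygens and their two arene carbons can exist as a spiro 1,3-benzodioxole; and H5, the C10 methyl and the C7 side chain share one face of the cis-decalin, as syn addition across C5=C10 of (S)-carvone would leave them. In one operation a benzodioxol-2-yl radical adds to C5 and the C10 enolate closes ring A, joining both halves and setting C5 and C10. The precursors are hydrated carvone and a 2-(3-chloropropyl)benzodioxole; methyl finally opens the ketal.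

Key step: step 6

Assumption: the terpene carbons are numbered as in eudesmane (C4 carries O-aryl and CH3, C5 and C10 are the ring-fusion carbons, C7 carries C(CH3)2OH, C9 is the ring B CH2 on C10), "cis-eudesmane" means H5 and the C10 methyl on one face, and the target is then (4R,5S,7R,10R).

Step 1
Reactants: 1 (S)-(+)-carvone
Product: 2 (S)-5-(2-hydroxypropan-2-yl)-2-methylcyclohex-2-en-1-one
Conditions: 50% aq. H2SO4, 0 °C
Reagents that add atoms: water, O
Why: Acid-catalysed Markovnikov hydration, in which the isopropenyl group gives a tertiary cation that water traps while the protonated enone resists addition; the carvone stereocenter (later C7) is not involved.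

Step 2
Reactants: 3 4-bromo-2,6-difluorobenzaldehyde; 4 4-bromophenol
Product: 5 4-bromo-2-(4-bromophenoxy)-6-fluorobenzaldehyde
Conditions: K2CO3 (1.1 equiv), DMF, 0 °C to rt
Reagents that add atoms: none
Why: SNAr ortho to the formyl group; the first aryloxy group deactivates the ring, so one equivalent of phenoxide should stop at the mono ether.

Step 3
Reactants: 5 4-bromo-2-(4-bromophenoxy)-6-fluorobenzaldehyde
Product: 6 4-bromo-2-(4-bromophenoxy)-6-hydroxybenzaldehyde
Conditions: KOH (2.5 equiv), DMSO/H2O, 60 °C; then aq. HCl
Reagents that add atoms: potassium hydroxide, [K+].[OH-]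
Why: A second SNAr, by hydroxide on the remaining formyl-activated fluoride; the phenoxide that forms switches off further substitution and hydride-transfer chemistry of the aldehyde.

Step 4
Reactants: 6 4-bromo-2-(4-bromophenoxy)-6-hydroxybenzaldehyde
Product: 8 5-bromo-3-(4-bromophenoxy)benzene-1,2-diol, via aryl formate 7 (not isolated)
Conditions: 30% H2O2, NaOH, THF/H2O, 0 °C to rt; then aq. HCl
Reagents that add atoms: hydrogen peroxide, OO
Why: Dakin oxidation, in which hydroperoxide adds to the ortho-hydroxy aldehyde, the electron-rich aryl group migrates to oxygen and the formate is hydrolysed in the same flask, so the former CHO carbon carries the central OH.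

Step 5
Reactants: 8 5-bromo-3-(4-bromophenoxy)benzene-1,2-diol; 9 4-chloro-1,1-dimethoxybutane
Product: 10 6-bromo-4-(4-bromophenoxy)-2-(3-chloropropyl)-1,3-benzodioxole (racemic)
Conditions: TsOH·H2O (5 mol%), toluene, 110 °C, MeOH distilled off
Reagents that add atoms: none
Why: Acid-catalysed transacetalisation of a catechol with an aldehyde dimethyl acetal, driven by removal of methanol; the acetal carbon is formed racemic, which does not matter because it becomes a planar radical.

Step 6
Reactants: 2 (S)-5-(2-hydroxypropan-2-yl)-2-methylcyclohex-2-en-1-one; 10 6-bromo-4-(4-bromophenoxy)-2-(3-chloropropyl)-1,3-benzodioxole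
Product: 12 4-ketal (with catechol 8) of (5S,7S,10S)-11-hydroxy-15-nor-cis-eudesmane-4,9-dione as both ketal epimers, via Giese adduct 11 (not isolated)
Conditions: 2 (1 equiv), 10 (1.3 equiv), (n-Bu4N)4W10O32 (3 mol%), MeCN, 390 nm LEDs, rt; evaporate; KOtBu (3 equiv), THF/t-BuOH, 0 to 45 °C
Reagents that add atoms: none
Why: Proposed new method: photoexcited decatungstate should abstract the acetal hydrogen of 10, the resulting nucleophilic dioxy-substituted radical (a masked acyl radical) adds to the enone β carbon C5 of 2 and hydrogen back-transfer gives ketone 11; KOtBu then equilibrates the enolates and the C10 enolate displaces chloride at C1. The closest known reactions are decatungstate hydrogen-atom-transfer Giese additions of 1,3-benzodioxole and 2-alkyl-1,3-dioxolane C–H bonds to enones and the base-mediated cycloalkylation of 3-(4-halobutyl)-2-methylcyclohexanones to cis-fused angular-methyl decalones; joining them as one annulation on a 2-alkylbenzodioxole and a carvone-type enone is the untested part. Ring A closes by 6-exo-tet C-alkylation of the enolate (enolate double bond exocyclic to the new ring), the only closure that gives an unstrained ring. C5 is set by attack of the bulky radical anti to the C7 hydroxyisopropyl group on the half-chair enone (3,5-trans), and C10 is set because allylic strain with the C10 methyl holds the ketal carbon pseudo-axial, so its three-carbon tether reaches C10 only from the face that already carries C4, which gives the cis fusion with methyl syn to H5. The step needs abstraction at the O–CH–O bond and not at the allylic or α-keto C–H bonds of 2, which the weak, hydridic acetal C–H and the polarity mismatch of the electron-poor C–H bonds should secure; C4 forms as both ketal epimers, which converge in step 10, and because C4 is never a ketone C5 cannot epimerise.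

Step 7
Reactants: 12 4-ketal (with catechol 8) of (5S,7S,10S)-11-hydroxy-15-nor-cis-eudesmane-4,9-dione
Product: 13 C9 tosylhydrazone of 12
Conditions: TsNHNH2 (1.5 equiv), EtOH, 78 °C
Reagents that add atoms: 4-methylbenzenesulfonohydrazide, Cc1ccc(cc1)S(=O)(=O)NN
Why: Hydrazone condensation at the only carbonyl group, heated because C9 is flanked by the quaternary C10; the catechol ketal and the tertiary alcohol are inert.

Step 8
Reactants: 13 C9 tosylhydrazone of 12
Product: 14 ketal (with catechol 8) of (5S,7R,10R)-11-hydroxy-15-nor-cis-eudesman-4-one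
Conditions: catecholborane (4 equiv), CHCl3, 0 °C to rt; then NaOAc·3H2O, 60 °C
Reagents that add atoms: none
Why: Kabalka reduction of a tosylhydrazone, in which the borane adds hydride to C=N and acetate then triggers loss of sulfinate and N2, so C9 becomes CH2 without touching the aryl bromides, the ketal or any stereocenter.

Step 9
Reactants: 14 ketal (with catechol 8) of (5S,7R,10R)-11-hydroxy-15-nor-cis-eudesman-4-one; 15 allyltributylstannane
Product: 16 ketal of (5S,7R,10R)-11-hydroxy-15-nor-cis-eudesman-4-one with 5-allyl-3-(4-allylphenoxy)benzene-1,2-diol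
Conditions: Pd(PPh3)4 (10 mol%), 15 (3 equiv), DMF, 100 °C
Reagents that add atoms: none
Why: Double Stille coupling of the two aryl bromides with the allylstannane under neutral conditions, which the ketal (the only phenol protection) and the tertiary alcohol tolerate.

Step 10
Reactants: 16 ketal of (5S,7R,10R)-11-hydroxy-15-nor-cis-eudesman-4-one with 5-allyl-3-(4-allylphenoxy)benzene-1,2-diol; 17 trimethylaluminium
Product: 18 2-(4-allylphenoxy)-4-allyl-6-{[(4R,5S,7R,10R)-11-hydroxy-cis-eudesman-4-yl]oxy}phenol (target)
Conditions: Me3Al (6 equiv), CH2Cl2, −20 °C to rt; aq. Rochelle salt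
Reagents that add atoms: none
Why: Alkylative ketal cleavage by Me3Al, known for ketals, acetonides and 2,2-disubstituted benzodioxoles: aluminium held between the central dioxole oxygen and the neighbouring diaryl ether oxygen (and the chelated aluminium phenoxide it turns into) should make the central C4–O bond ionise, both ketal epimers give one aryloxycarbenium ion, and methyl adds from the equatorial face because the axial face is blocked by the syn-axial C9 methylene, leaving O-aryl axial (4R).

Compound list
1 | (S)-(+)-carvone | CC1=CC[C@@H](CC1=O)C(C)=C | starting material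
2 | (S)-5-(2-hydroxypropan-2-yl)-2-methylcyclohex-2-en-1-one | CC1=CC[C@@H](CC1=O)C(C)(C)O | intermediate
3 | 4-bromo-2,6-difluorobenzaldehyde | O=Cc1c(F)cc(Br)cc1F | starting material
4 | 4-bromophenol | Oc1ccc(Br)cc1 | starting material
5 | 4-bromo-2-(4-bromophenoxy)-6-fluorobenzaldehyde | O=Cc1c(F)cc(Br)cc1Oc1ccc(Br)cc1 | intermediate
6 | 4-bromo-2-(4-bromophenoxy)-6-hydroxybenzaldehyde | O=Cc1c(O)cc(Br)cc1Oc1ccc(Br)cc1 | intermediate
7 | 4-bromo-2-(4-bromophenoxy)-6-hydroxyphenyl formate | O=COc1c(O)cc(Br)cc1Oc1ccc(Br)cc1 | intermediate
8 | 5-bromo-3-(4-bromophenoxy)benzene-1,2-diol | Oc1cc(Br)cc(Oc2ccc(Br)cc2)c1O | intermediate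
9 | 4-chloro-1,1-dimethoxybutane | COC(OC)CCCCl | starting material
10 | 6-bromo-4-(4-bromophenoxy)-2-(3-chloropropyl)-1,3-benzodioxole (racemic) | ClCCCC1Oc2cc(Br)cc(Oc3ccc(Br)cc3)c2O1 | intermediate
11 | (3S,5S)-3-[6-bromo-4-(4-bromophenoxy)-2-(3-chloropropyl)-1,3-benzodioxol-2-yl]-5-(2-hydroxypropan-2-yl)-2-methylcyclohexan-1-one (mixture at ring C2 and at the ketal carbon) | CC1C(=O)C[C@@H](C(C)(C)O)C[C@@H]1C1(CCCCl)Oc2cc(Br)cc(Oc3ccc(Br)cc3)c2O1 | intermediate
12 | 4-ketal (with catechol 8) of (5S,7S,10S)-11-hydroxy-15-nor-cis-eudesmane-4,9-dione, both ketal epimers | Brc1ccc(Oc2cc(Br)cc3c2OC2(CCC[C@]4(C)C(=O)C[C@@H](C(C)(C)O)C[C@@H]42)O3)cc1 | intermediate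
13 | C9 tosylhydrazone of 12 | Brc1ccc(Oc2cc(Br)cc3c2OC2(CCC[C@]4(C)C(=NNS(=O)(=O)c5ccc(C)cc5)C[C@@H](C(C)(C)O)C[C@@H]42)O3)cc1 | intermediate
14 | ketal (with catechol 8) of (5S,7R,10R)-11-hydroxy-15-nor-cis-eudesman-4-one, both ketal epimers | Brc1ccc(Oc2cc(Br)cc3c2OC2(CCC[C@]4(C)CC[C@@H](C(C)(C)O)C[C@@H]42)O3)cc1 | intermediate
15 | allyltributylstannane | C=CC[Sn](CCCC)(CCCC)CCCC | starting material
16 | ketal of (5S,7R,10R)-11-hydroxy-15-nor-cis-eudesman-4-one with 5-allyl-3-(4-allylphenoxy)benzene-1,2-diol, both ketal epimers | C=CCc1ccc(Oc2cc(CC=C)cc3c2OC2(CCC[C@]4(C)CC[C@@H](C(C)(C)O)C[C@@H]42)O3)cc1 | intermediate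
17 | trimethylaluminium | C[Al](C)C | starting material
18 | 2-(4-allylphenoxy)-4-allyl-6-{[(4R,5S,7R,10R)-11-hydroxy-cis-eudesman-4-yl]oxy}phenol (CNP0254037.2) | C=CCc1ccc(Oc2cc(CC=C)cc(O[C@]3(C)CCC[C@]4(C)CC[C@@H](C(C)(C)O)C[C@@H]43)c2O)cc1 | target

Total steps: 10. Longest linear sequence: 9 steps (3 and 4 to 18, steps 2 to 10); step 1 makes the second fragment.

Steps most likely to fail

Step 6 (Proposed new method). Hydrogen abstraction may occur at C–H bonds of 2 instead of the acetal C–H, the hindered tertiary radical may add too slowly to the α-methyl enone, or face selectivity at C5 may be incomplete. The fallback makes the same benzodioxol-2-yl radical by photoredox decarboxylation instead of hydrogen abstraction, which is known chemistry for α-oxy and α,α-dioxy acids with enones. It sets out from catechol 8. Condensation with ethyl 5-chloro-2-oxopentanoate (P2O5, toluene, 80 °C) should give ethyl 6-bromo-4-(4-bromophenoxy)-2-(3-chloropropyl)-1,3-benzodioxole-2-carboxylate F1, and LiOH (THF/H2O) the corresponding 2-carboxylic acid F2. Irradiation of F2 with 2, Ir[dF(CF3)ppy]2(dtbbpy)PF6 (1 mol%) and K2HPO4 in DMF (blue LEDs) should give Giese adduct 11, this time isolated and purified. KOtBu in THF/t-BuOH then closes ring A, and the route is rejoined at 12.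

Step 10. The outer instead of the central C4–O bond may ionise, because the diaryl ether oxygen is only a weak donor for aluminium, or the aryloxycarbenium ion may lose a proton to give an enol ether. The fallback hands regiocontrol to a substrate-bound magnesium chelate and reverses the last two steps, so the ring is opened on the dibromide and the allyl groups are put on the free phenol. It sets out from 14. MeMgBr (6 equiv) in toluene at 90 °C, with the ether distilled off, is the Grignard cleavage long known for 2,2-dialkyl-1,3-benzodioxoles. Magnesium bridging the central dioxole oxygen and the diaryl ether oxygen should make that oxygen the leaving phenoxide, with methyl again entering from the equatorial face. This should give 4-bromo-2-(4-bromophenoxy)-6-{[(4R,5S,7R,10R)-11-hydroxy-cis-eudesman-4-yl]oxy}phenol F3. Double Stille allylation of F3 with 15 (Pd(PPh3)4, DMF, 100 °C) comes back to the route at 18.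

Step 7. Condensation at the C9 carbonyl, which sits next to the quaternary C10, may stall, and without a clean hydrazone the reduction in step 8 cannot proceed. The fallback removes the C9 oxygen through the alcohol by a radical chain (Barton–McCombie deoxygenation); the bromides must be allylated first because tin hydride would remove them. It sets out from ketone 12. Double Stille allylation with 15 should give the diallyl analogue of ketone 12 F4, and NaBH4 in MeOH its C9 alcohol F5 (either epimer). 1,1'-Thiocarbonyldiimidazole with DMAP in 1,2-dichloroethane at 80 °C should acylate only the secondary hydroxyl, giving the O-(imidazol-1-ylcarbonothioyl) derivative F6. Bu3SnH and AIBN in toluene at 100 °C then give 16, where the route is rejoined.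

Further compounds
F1 | step 6 | ethyl 6-bromo-4-(4-bromophenoxy)-2-(3-chloropropyl)-1,3-benzodioxole-2-carboxylate | CCOC(=O)C1(CCCCl)Oc2cc(Br)cc(Oc3ccc(Br)cc3)c2O1
F2 | step 6 | 6-bromo-4-(4-bromophenoxy)-2-(3-chloropropyl)-1,3-benzodioxole-2-carboxylic acid | OC(=O)C1(CCCCl)Oc2cc(Br)cc(Oc3ccc(Br)cc3)c2O1
F3 | step 10 | 4-bromo-2-(4-bromophenoxy)-6-{[(4R,5S,7R,10R)-11-hydroxy-cis-eudesman-4-yl]oxy}phenol | Brc1ccc(Oc2cc(Br)cc(O[C@]3(C)CCC[C@]4(C)CC[C@@H](C(C)(C)O)C[C@@H]43)c2O)cc1
F4 | step 7 | diallyl analogue of ketone 12 (both bromides replaced by allyl) | C=CCc1ccc(Oc2cc(CC=C)cc3c2OC2(CCC[C@]4(C)C(=O)C[C@@H](C(C)(C)O)C[C@@H]42)O3)cc1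
F5 | step 7 | C9 alcohol from F4 (either C9 epimer) | C=CCc1ccc(Oc2cc(CC=C)cc3c2OC2(CCC[C@]4(C)C(O)C[C@@H](C(C)(C)O)C[C@@H]42)O3)cc1
F6 | step 7 | O-(1H-imidazol-1-ylcarbonothioyl) derivative of F5 | C=CCc1ccc(Oc2cc(CC=C)cc3c2OC2(CCC[C@]4(C)C(OC(=S)n5ccnc5)C[C@@H](C(C)(C)O)C[C@@H]42)O3)cc1
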